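The disconnection cuts the cyclohexane ring at C2–C3 and C1–C6, so that a base-catalysed asymmetric Diels–Alder reaction between 3-hydroxy-4-methyl-2-pyrone and methacrolein builds the carbocycle inside a 2-oxabicyclo[2.2.2]octenone. The feature exploited is that, in the target, the C3 ester oxygen and side-chain carbon C7 lie on one face of the six-membered ring while the C6 epoxide oxygen lies on the other: a lactone bridge C7(=O)–O–C3 enforces exactly this, and the bridgehead hydroxyl becomes the C6 oxygen. One operation thus sets C3 and C6 and leaves the C4=C5 alkene for a hydroxyl-delivered epoxide closure. The diene is an oxygenated pyrone made in three steps; the dienophile is bought.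

Key step: step 4

Numbering used for the target: ring C1 (CMe2), C2, C3 (CH–O-acyl), C4, C5 (C–CH3, epoxide), C6 (epoxide carbon bearing the chain); chain C7=C8–C9(=O)–C10.

In step 4, whichever catalyst pseudoenantiomer delivers the enantiomer drawn for 9 is taken.

Remark: a 2,5-dioxopentanoate would close under acid to a furan-2-carboxylate (Paal–Knorr) and not to the pyrone, so the diene is reached through a 5-hydroxy-2-oxo acid, for which only the δ-lactone mode is productive, and is dehydrogenated afterwards.

Step 1
Reactants: 1 3-methyloxolan-2-one (α-methyl-γ-butyrolactone, racemic); 2 diethyl oxalate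
Product: 3 ethyl 2-(3-methyl-2-oxooxolan-3-yl)-2-oxoacetate (racemic)
Conditions: LiN(i-Pr)2 (1.05 equiv), THF, −78 °C; enolate added to 2 (2 equiv), THF, −78 °C; AcOH quench
Reagents that add atoms: diethyl oxalate (2), CCOC(=O)C(=O)OCC
Why: Crossed Claisen condensation, in which the preformed lactone lithium enolate is C-acylated by the non-enolisable and highly electrophilic oxalate at low temperature; the new quaternary centre is racemic and is removed again in step 2.

Step 2
Reactants: 3 ethyl 2-(3-methyl-2-oxooxolan-3-yl)-2-oxoacetate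
Product: 5 3-hydroxy-4-methyl-5,6-dihydro-2H-pyran-2-one, via 5-hydroxy-3-methyl-2-oxopentanoic acid 4 (not isolated)
Conditions: 2 M H2SO4 (aq), reflux; continuous EtOAc extraction
Reagents that add atoms: water, O
Why: Acid hydrolysis of ester and lactone, decarboxylation of the resulting β-keto acid and six-membered relactonisation (the oxalyl-lactone route to α-keto-δ-lactones) should give the enolised keto lactone, because with C6 at the alcohol oxidation level the competing five-membered hemiketal cannot aromatise to a furan.

Step 3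
Reactants: 5 3-hydroxy-4-methyl-5,6-dihydro-2H-pyran-2-one
Product: 7 3-hydroxy-4-methyl-2H-pyran-2-one, via 4-bromo-4-methyloxane-2,3-dione 6 (not isolated)
Conditions: Br2 (1.0 equiv), CH2Cl2, 0 °C; solvent swap; Li2CO3, LiBr, DMF, 90 °C; aq. HCl work-up
Reagents that add atoms: none
Why: Electrophilic bromination of the enol at C4 followed by dehydrobromination toward the ring CH2 (halogenation–dehydrohalogenation of a ketone) should give a 3-oxo-3,6-dihydropyranone that tautomerises irreversibly to the hydroxypyrone.

Step 4
Reactants: 7 3-hydroxy-4-methyl-2H-pyran-2-one; 8 methacrolein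
Product: 9 (1S,4R,5S)-4-hydroxy-5,8-dimethyl-3-oxo-2-oxabicyclo[2.2.2]oct-7-ene-5-carbaldehyde (formyl group on the side of the C7=C8 bridge)
Conditions: 9-O-benzylcupreine or 9-O-benzylcupreidine (10 mol %, the one that gives 9 as drawn), 8 (3 equiv), EtOAc, 0 °C to rt
Reagents that add atoms: none
Why: The quinuclidine nitrogen of the catalyst deprotonates the 3-hydroxyl of 7, and the dienolate, ion-paired and hydrogen-bonded to the catalyst, adds through pyrone C6 to the β-carbon of 8 (target bond C2–C3), after which the enolate α-carbon attacks the pyrone C3 carbonyl (target bond C1–C6), a stepwise or strongly asynchronous [4+2]. The closest known reaction type is the amine- or cinchona-base-catalysed Diels–Alder reaction of 3-hydroxy-2-pyrones with electron-poor alkenes in which the CO2 bridge is kept. The carbocycle closes by a 6-exo-trig aldol-type attack (equivalently the second suprafacial bond of the cycloaddition), and this same bond turns the pyranone into the lactone bridge of the bicyclo[2.2.2] cage, so both rings arise in one closure. The two bridgehead centres (C1 and C4 of 9, later C3 and C6 of the target) are fixed relative to each other by the bridge and in the absolute sense by the dienolate face that the chiral ion pair leaves open, whereas C5 follows from the endo or exo placement of the formyl group and is erased in step 5, so its epimer serves equally. The step needs regio- and enantiofacial selectivity: the first comes from the polarity match between nucleophilic pyrone C6 and the enal β-carbon, the second from the bifunctional catalyst. Mild conditions at or below room temperature should keep the adduct from losing CO2 or reverting by retro-aldol cleavage.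

Step 5
Reactants: 9 (1S,4R,5S)-4-hydroxy-5,8-dimethyl-3-oxo-2-oxabicyclo[2.2.2]oct-7-ene-5-carbaldehyde
Product: 11 (1S,4S)-4-hydroxy-5,5,8-trimethyl-2-oxabicyclo[2.2.2]oct-7-en-3-one, via tosylhydrazone 10 (not isolated)
Conditions: TsNHNH2 (1.05 equiv), THF, rt; solvent exchange to CHCl3; catecholborane (3 equiv), 0 °C to rt; NaOAc·3H2O, 55 °C
Reagents that add atoms: none
Why: Condensation to the tosylhydrazone, its reduction by catecholborane and acetate-induced loss of sulfinate and dinitrogen from the diazene (a mild deoxygenation of the Wolff–Kishner family) should turn the neopentyl formyl group into methyl without a base strong enough for retro-aldol opening, and C5 becomes a non-stereogenic gem-dimethyl carbon.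

Step 6
Reactants: 11 (1S,4S)-4-hydroxy-5,5,8-trimethyl-2-oxabicyclo[2.2.2]oct-7-en-3-one
Product: 12 (1S,4S)-5,5,8-trimethyl-2-oxabicyclo[2.2.2]oct-7-ene-3,4-diol (lactol, both C3 anomers)
Conditions: i-Bu2AlH (2.5 equiv), CH2Cl2, −78 °C; aq. KNaC4H4O6 (potassium sodium tartrate)
Reagents that add atoms: none
Why: Partial hydride reduction of the bridged lactone by i-Bu2AlH should stop at the lactol because the tetrahedral aluminium hemiacetal is held in the bicycle until work-up; the lactol carbon forms as an inconsequential anomer mixture.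

Step 7
Reactants: 12 (1S,4S)-5,5,8-trimethyl-2-oxabicyclo[2.2.2]oct-7-ene-3,4-diol; 13 1-(triphenyl-λ5-phosphanylidene)propan-2-one (acetonylidenetriphenylphosphorane)
Product: 15 (3E)-4-[(1S,4S)-1,4-dihydroxy-2,6,6-trimethylcyclohex-2-en-1-yl]but-3-en-2-one, via open hydroxy aldehyde 14 (not isolated)
Conditions: 13 (2 equiv), toluene, 80 °C
Reagents that add atoms: 1-(triphenyl-λ5-phosphanylidene)propan-2-one (13), CC(=O)C=P(c1ccccc1)(c1ccccc1)c1ccccc1
Why: Wittig olefination of the ring-opened hydroxy aldehyde by the ketone-stabilised ylide should give the E-enone under thermodynamic control and free the C3 hydroxyl without touching the C3 or C6 centres.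

Step 8
Reactants: 15 (3E)-4-[(1S,4S)-1,4-dihydroxy-2,6,6-trimethylcyclohex-2-en-1-yl]but-3-en-2-one; 16 myristoyl chloride
Product: 17 (1S,4S)-4-hydroxy-3,5,5-trimethyl-4-[(1E)-3-oxobut-1-en-1-yl]cyclohex-2-en-1-yl tetradecanoate
Conditions: 16 (1.1 equiv), pyridine, DMAP (5 mol %), CH2Cl2, 0 °C
Reagents that add atoms: myristoyl chloride (16), CCCCCCCCCCCCCC(=O)Cl
Why: DMAP-catalysed acylation (nucleophilic acyl substitution) of the secondary allylic C3 hydroxyl should be far faster than that of the tertiary, doubly allylic C6 hydroxyl, so the monoester forms with retention at C3.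

Step 9
Reactants: 17 (1S,4S)-4-hydroxy-3,5,5-trimethyl-4-[(1E)-3-oxobut-1-en-1-yl]cyclohex-2-en-1-yl tetradecanoate
Product: 18 (1S,4S,6R)-2,2,6-trimethyl-1-[(1E)-3-oxobut-1-en-1-yl]-7-oxabicyclo[4.1.0]heptan-4-yl tetradecanoate (the target; 3S,5R,6S in the numbering above)
Conditions: N,N'-bis(3,5-di-tert-butylsalicylidene)-1,2-cyclohexanediaminocobalt, C36H52CoN2O2 (divalent cobalt, 5 mol %), N-fluoro-2,4,6-trimethylpyridinium triflate (1.5 equiv), PhSiH3 (1.5 equiv), CH2Cl2, 0 °C to rt
Reagents that add atoms: none
Why: Hydrogen-atom transfer from a cobalt hydride (trivalent cobalt) to C4 of the trisubstituted alkene gives the tertiary C5 radical, whose oxidation (radical–polar crossover) lets the neighbouring C6 hydroxyl close the oxirane, which is the cobalt-salen cycloisomerisation of tertiary allylic alcohols to epoxides; since a three-membered ring can only be cis-fused, the C6 oxygen sets C5 as R.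

Compound list
1 | 3-methyloxolan-2-one (α-methyl-γ-butyrolactone, racemic) | CC1CCOC1=O | starting material
2 | diethyl oxalate | CCOC(=O)C(=O)OCC | starting material
3 | ethyl 2-(3-methyl-2-oxooxolan-3-yl)-2-oxoacetate (racemic) | CCOC(=O)C(=O)C1(C)CCOC1=O | intermediate
4 | 5-hydroxy-3-methyl-2-oxopentanoic acid (racemic, not isolated) | CC(CCO)C(=O)C(=O)O | intermediate
5 | 3-hydroxy-4-methyl-5,6-dihydro-2H-pyran-2-one (enol form of 4-methyloxane-2,3-dione) | CC1=C(O)C(=O)OCC1 | intermediate
6 | 4-bromo-4-methyloxane-2,3-dione (racemic, not isolated) | CC1(Br)CCOC(=O)C1=O | intermediate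
7 | 3-hydroxy-4-methyl-2H-pyran-2-one | O=C1OC=CC(C)=C1O | intermediate
8 | methacrolein (2-methylprop-2-enal) | CC(=C)C=O | starting material
9 | (1S,4R,5S)-4-hydroxy-5,8-dimethyl-3-oxo-2-oxabicyclo[2.2.2]oct-7-ene-5-carbaldehyde | O=C1O[C@H]2C[C@](C)(C=O)[C@]1(O)C(C)=C2 | intermediate
10 | N'-[(E)-[(1S,4R,5R)-4-hydroxy-5,8-dimethyl-3-oxo-2-oxabicyclo[2.2.2]oct-7-en-5-yl]methylidene]-4-methylbenzenesulfonohydrazide (tosylhydrazone, not isolated) | O=C1O[C@H]2C[C@](C)(/C=N/NS(=O)(=O)c3ccc(C)cc3)[C@]1(O)C(C)=C2 | intermediate
11 | (1S,4S)-4-hydroxy-5,5,8-trimethyl-2-oxabicyclo[2.2.2]oct-7-en-3-one | O=C1O[C@H]2CC(C)(C)[C@]1(O)C(C)=C2 | intermediate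
12 | (1S,4S)-5,5,8-trimethyl-2-oxabicyclo[2.2.2]oct-7-ene-3,4-diol (lactol, both C3 anomers) | OC1O[C@H]2CC(C)(C)[C@]1(O)C(C)=C2 | intermediate
13 | 1-(triphenyl-λ5-phosphanylidene)propan-2-one | CC(=O)C=P(c1ccccc1)(c1ccccc1)c1ccccc1 | starting material
14 | (1S,4S)-1,4-dihydroxy-2,6,6-trimethylcyclohex-2-ene-1-carbaldehyde (open form of 12, not isolated) | O[C@H]1CC(C)(C)[C@@](O)(C=O)C(C)=C1 | intermediate
15 | (3E)-4-[(1S,4S)-1,4-dihydroxy-2,6,6-trimethylcyclohex-2-en-1-yl]but-3-en-2-one | O[C@H]1CC(C)(C)[C@@](O)(/C=C/C(C)=O)C(C)=C1 | intermediate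
16 | myristoyl chloride (tetradecanoyl chloride) | CCCCCCCCCCCCCC(=O)Cl | starting material
17 | (1S,4S)-4-hydroxy-3,5,5-trimethyl-4-[(1E)-3-oxobut-1-en-1-yl]cyclohex-2-en-1-yl tetradecanoate | CCCCCCCCCCCCCC(=O)O[C@H]1CC(C)(C)[C@@](O)(/C=C/C(C)=O)C(C)=C1 | intermediate
18 | (1S,4S,6R)-2,2,6-trimethyl-1-[(1E)-3-oxobut-1-en-1-yl]-7-oxabicyclo[4.1.0]heptan-4-yl tetradecanoate | CCCCCCCCCCCCCC(=O)O[C@H]1CC(C)(C)[C@]2(/C=C/C(C)=O)O[C@]2(C)C1 | target

Total step count: 9. Longest linear sequence: 9 steps (1 to 18).

Steps most likely to fail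

Step 4. The hindered 4-methyl dienolate may add slowly to the α-branched enal, the intermediate enolate may be protonated before the crowded C1–C6 bond closes, and the chiral ion pair may discriminate poorly between the two dienolate faces. The fallback gives up asymmetric catalysis and resolves instead. It sets out from 7 and 8, which are combined with a small achiral amine (Et3N, 20 mol %, CH2Cl2, rt) to give the racemic adduct F1. This is carried through the conditions of step 5, by way of the racemic tosylhydrazone F2, to the racemic lactone F3. The enantiomers of F3 are separated by preparative chromatography on a chiral stationary phase (amylose tris(3,5-dimethylphenylcarbamate), supercritical CO2/MeOH). The (1S,4S) enantiomer is compound 11, where the route is rejoined.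

Step 9. Hydrogen-atom transfer may go to the enone alkene instead of C4=C5. The C5 cation may also suffer a 1,2-shift of a C6 substituent (ring contraction), or be captured by the C3 ester carbonyl instead of the C6 hydroxyl. The fallback closes the oxirane before enone and ester exist. It sets out from 11, which LiAlH4 (THF, 0 °C) reduces to (1S,4S)-1-(hydroxymethyl)-2,6,6-trimethylcyclohex-2-ene-1,4-diol F4. The cobalt-hydride cycloisomerisation of step 9, now on a substrate with a single alkene, should give (1R,4S,6R)-1-(hydroxymethyl)-2,2,6-trimethyl-7-oxabicyclo[4.1.0]heptan-4-ol F5. Selective oxidation of the primary alcohol (TEMPO cat., PhI(OAc)2, CH2Cl2, rt) gives (1S,4S,6R)-4-hydroxy-2,2,6-trimethyl-7-oxabicyclo[4.1.0]heptane-1-carbaldehyde F6, an epoxy aldehyde of a well-used class. Wittig reaction with 13 (toluene, 80 °C) gives (3E)-4-[(1S,4S,6R)-4-hydroxy-2,2,6-trimethyl-7-oxabicyclo[4.1.0]heptan-1-yl]but-3-en-2-one F7. Acylation with 16 under the conditions of step 8 returns to the route at 18.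

Step 7. The weakly nucleophilic keto ylide may condense only slowly with the hindered, largely lactol-masked aldehyde. At the temperature then needed, the α-hydroxy aldehyde can undergo α-ketol rearrangement, or the freed C3 hydroxyl can add back to the new enone. The fallback replaces the thermal ylide condensation by phosphonate-carbanion olefination (Horner–Wadsworth–Emmons). It sets out from 12, which is treated with dimethyl (2-oxopropyl)phosphonate, LiCl and i-Pr2NEt in MeCN at rt. It comes back to the route at 15 and makes no compound outside the list (F0).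

Further compounds
F1 | step 4 | racemic 4-hydroxy-5,8-dimethyl-3-oxo-2-oxabicyclo[2.2.2]oct-7-ene-5-carbaldehyde (racemate of 9, both enantiomers written) | O=C1O[C@H]2C[C@](C)(C=O)[C@]1(O)C(C)=C2.O=C1O[C@@H]2C[C@@](C)(C=O)[C@@]1(O)C(C)=C2
F2 | step 4 | racemic tosylhydrazone of F1 (racemate of 10, both enantiomers written) | O=C1O[C@H]2C[C@](C)(/C=N/NS(=O)(=O)c3ccc(C)cc3)[C@]1(O)C(C)=C2.O=C1O[C@@H]2C[C@@](C)(/C=N/NS(=O)(=O)c3ccc(C)cc3)[C@@]1(O)C(C)=C2
F3 | step 4 | racemic 4-hydroxy-5,5,8-trimethyl-2-oxabicyclo[2.2.2]oct-7-en-3-one (racemate of 11, both enantiomers written) | O=C1O[C@H]2CC(C)(C)[C@]1(O)C(C)=C2.O=C1O[C@@H]2CC(C)(C)[C@@]1(O)C(C)=C2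
F4 | step 9 | (1S,4S)-1-(hydroxymethyl)-2,6,6-trimethylcyclohex-2-ene-1,4-diol | O[C@H]1CC(C)(C)[C@@](O)(CO)C(C)=C1
F5 | step 9 | (1R,4S,6R)-1-(hydroxymethyl)-2,2,6-trimethyl-7-oxabicyclo[4.1.0]heptan-4-ol | O[C@H]1CC(C)(C)[C@]2(CO)O[C@]2(C)C1
F6 | step 9 | (1S,4S,6R)-4-hydroxy-2,2,6-trimethyl-7-oxabicyclo[4.1.0]heptane-1-carbaldehyde | O[C@H]1CC(C)(C)[C@]2(C=O)O[C@]2(C)C1
F7 | step 9 | (3E)-4-[(1S,4S,6R)-4-hydroxy-2,2,6-trimethyl-7-oxabicyclo[4.1.0]heptan-1-yl]but-3-en-2-one | O[C@H]1CC(C)(C)[C@]2(/C=C/C(C)=O)O[C@]2(C)C1
F0 | step 7 | none | none
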